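**Retrosynthetic overview**
- The oxirane is the only ring formed and is closed last: C8–O/C9–O disconnection to the fully acylated 8,9-alkene (a 10-isobutyryloxy-8,9-dehydrothymol diester). Ring closure is a direct, catalyst-controlled oxygen-atom transfer from an iron-oxo oxidant, as the plant oxygenase is presumed to do, and it sets the single (R) stereocentre.
- C10–O: isobutyrate ⇒ allylic alcohol ⇒ allylic C–H oxygenation of the 8,9-dehydrothymol-type aryl tiglate (the biosynthetic order: desaturated side chain, C10 oxygenation, acylation, epoxidation).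
- Aryl–C8 bond and aryl ester: Suzuki–Miyaura coupling of an ortho-bromophenol with an isopropenyl boronate, with tigloylation in the same flask.
- C–Br: regioselective bromination of 4-methoxy-3-methylphenol; the benzene ring is bought.

The iron catalyst, paired with the matched isoleucine-derived co-ligand, is defined as the enantiomer that delivers the (R)-epoxide; the choice is settled on the first run by chiral HPLC against racemic material.

**Route**

Step 1
Reactants: 1 4-methoxy-3-methylphenol; 2 N-bromosuccinimide
Product: 3 2-bromo-4-methoxy-5-methylphenol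
Conditions: NBS (1.0 equiv), MeCN, 0 °C, 1 h, dark
Reagents that add atoms: N-bromosuccinimide 2, O=C1CCC(=O)N1Br
Why: Electrophilic aromatic bromination in which the free OH is the strongest director, its para position is blocked by OMe, and of its two ortho positions the one flanked by the methyl group is hindered while the other is also para to that methyl group, so bromine enters there.

Step 2
Reactants: 3 2-bromo-4-methoxy-5-methylphenol; 4 isopropenylboronic acid pinacol ester (4,4,5,5-tetramethyl-2-(prop-1-en-2-yl)-1,3,2-dioxaborolane); 5 tigloyl chloride ((E)-2-methylbut-2-enoyl chloride)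
Product: 7 4-methoxy-5-methyl-2-(prop-1-en-2-yl)phenyl (E)-2-methylbut-2-enoate, via 2-isopropenyl-4-methoxy-5-methylphenol 6 (not isolated)
Conditions: PdCl2(dppf) (3 mol%), K2CO3 (4 equiv), 1,4-dioxane/H2O 4:1, 85 °C, 4 h; then 0 °C, tigloyl chloride (1.8 equiv), 1 h
Reagents that add atoms: isopropenylboronic acid pinacol ester 4, CC(=C)B1OC(C)(C)C(C)(C)O1; tigloyl chloride 5, C/C=C(\C)C(Cl)=O
Why: Suzuki–Miyaura coupling of the aryl bromide (as its phenoxide) with the alkenyl boronate forms the aryl–C8 bond, and the potassium phenoxide is then O-acylated in the same aqueous-organic mixture (Schotten–Baumann acylation) before the free o-isopropenylphenol can dimerise; the E geometry of the tiglate comes in with the acid chloride and no stereocentre is formed.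

Step 3
Reactants: 7 4-methoxy-5-methyl-2-(prop-1-en-2-yl)phenyl (E)-2-methylbut-2-enoate; 8 tert-butyl hydroperoxide
Product: 9 2-(3-hydroxyprop-1-en-2-yl)-4-methoxy-5-methylphenyl (E)-2-methylbut-2-enoate
Conditions: SeO2 (30 mol%), t-BuOOH (70% aq., 2.5 equiv), CH2Cl2, 20 °C, 24 h (stopped near 75% conversion, 7 recycled)
Reagents that add atoms: tert-butyl hydroperoxide 8, CC(C)(C)OO (its oxygen is relayed to carbon by the catalytic SeO2, O=[Se]=O)
Why: SeO2-catalysed allylic oxidation (Riley oxidation in its tert-butyl hydroperoxide variant: ene reaction, then 2,3-sigmatropic shift) attacks the more electron-rich 1,1-disubstituted alkene, whose only allylic C–H bonds are those of the C10 methyl group, and leaves the electron-poor tiglate alkene alone; no stereocentre is formed.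

Step 4
Reactants: 9 2-(3-hydroxyprop-1-en-2-yl)-4-methoxy-5-methylphenyl (E)-2-methylbut-2-enoate; 10 isobutyryl chloride (2-methylpropanoyl chloride)
Product: 11 4-methoxy-5-methyl-2-[3-(2-methylpropanoyloxy)prop-1-en-2-yl]phenyl (E)-2-methylbut-2-enoate
Conditions: i-PrCOCl (1.3 equiv), pyridine (2 equiv), DMAP (5 mol%), CH2Cl2, 0 °C, 1 h
Reagents that add atoms: isobutyryl chloride 10, CC(C)C(Cl)=O
Why: Pyridine/DMAP-catalysed O-acylation (nucleophilic acyl substitution) of the primary allylic alcohol is fast enough at 0 °C to outrun migration of the neighbouring aryl tiglate; no stereocentre is formed.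

Step 5
Reactants: 11 4-methoxy-5-methyl-2-[3-(2-methylpropanoyloxy)prop-1-en-2-yl]phenyl (E)-2-methylbut-2-enoate; 12 hydrogen peroxide
Product: 13 4-methoxy-5-methyl-2-[(2R)-2-[(2-methylpropanoyloxy)methyl]oxiran-2-yl]phenyl (E)-2-methylbut-2-enoate (the target)
Conditions: Fe(OTf)2(L) (2 mol%; L = C2-symmetric 1,1'-bis[(4-dimethylaminopyridin-2-yl)methyl]-2,2'-bipyrrolidine, the enantiomer that gives the (R)-epoxide), N-1,8-naphthaloylisoleucine (6 mol%, the matched enantiomer), 30% aq. H2O2 (1.8 equiv, syringe pump over 30 min), MeCN, −30 °C
Reagents that add atoms: hydrogen peroxide 12, OO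
Why: Proposed new method: a bioinspired non-heme iron asymmetric epoxidation in which the divalent iron complex and the amino-acid carboxylate split H2O2 heterolytically to an electrophilic iron-oxo carboxylate (formally pentavalent iron) that transfers its oxygen atom in one step to the more electron-rich 1,1-disubstituted styrenic alkene (not to the electron-poor tiglate alkene) inside the chiral pocket formed by the ligand and the isoleucine co-ligand, which selects the alkene face leading to the (R) oxirane; the closest known reaction type is the iron/H2O2/amino-acid epoxidation of alpha-alkylstyrenes, extended here to an alpha-(acyloxymethyl)styrene carrying an ortho ester.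

**Compound list**
1 | 4-methoxy-3-methylphenol | COc1ccc(O)cc1C | starting material
2 | N-bromosuccinimide | O=C1CCC(=O)N1Br | starting material
3 | 2-bromo-4-methoxy-5-methylphenol | COc1cc(Br)c(O)cc1C | intermediate
4 | isopropenylboronic acid pinacol ester | CC(=C)B1OC(C)(C)C(C)(C)O1 | starting material
5 | tigloyl chloride, (E)-2-methylbut-2-enoyl chloride | C/C=C(\C)C(Cl)=O | starting material
6 | 2-isopropenyl-4-methoxy-5-methylphenol (present in the flask as its potassium phenoxide) | C=C(C)c1cc(OC)c(C)cc1O | intermediate
7 | 4-methoxy-5-methyl-2-(prop-1-en-2-yl)phenyl (E)-2-methylbut-2-enoate | C/C=C(\C)C(=O)Oc1cc(C)c(OC)cc1C(C)=C | intermediate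
8 | tert-butyl hydroperoxide | CC(C)(C)OO | starting material
9 | 2-(3-hydroxyprop-1-en-2-yl)-4-methoxy-5-methylphenyl (E)-2-methylbut-2-enoate | C/C=C(\C)C(=O)Oc1cc(C)c(OC)cc1C(=C)CO | intermediate
10 | isobutyryl chloride | CC(C)C(Cl)=O | starting material
11 | 4-methoxy-5-methyl-2-[3-(2-methylpropanoyloxy)prop-1-en-2-yl]phenyl (E)-2-methylbut-2-enoate | C/C=C(\C)C(=O)Oc1cc(C)c(OC)cc1C(=C)COC(=O)C(C)C | intermediate
12 | hydrogen peroxide | OO | starting material
13 | 4-methoxy-5-methyl-2-[(2R)-2-[(2-methylpropanoyloxy)methyl]oxiran-2-yl]phenyl (E)-2-methylbut-2-enoate | C/C=C(\C)C(=O)Oc1cc(C)c(OC)cc1[C@]1(COC(=O)C(C)C)CO1 | target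

**Step count**
Total: 5 steps. Longest linear sequence: 5 steps (1 → 3 → 7 → 9 → 11 → 13).

**Steps most likely to fail, with fallbacks**

Step 5 is the main risk. The ortho-substituted, allylic-ester-bearing alkene lies outside the proven scope of the iron catalyst, the ee may fall short, and some oxidation of the tiglate alkene is possible. If the ee is below 98%, the product is polished by preparative HPLC on a chiral cellulose phase. The fallback replaces undirected oxygen transfer by hydroxyl-directed titanium–tartrate epoxidation (Sharpless asymmetric epoxidation). It sets out from alcohol 9: Ti(OiPr)4 (10 mol%), L-(+)-diethyl tartrate (12 mol%), tert-butyl hydroperoxide 8 (2 equiv), 4 Å molecular sieves, CH2Cl2, −20 °C gives 2-[(2S)-2-(hydroxymethyl)oxiran-2-yl]-4-methoxy-5-methylphenyl (E)-2-methylbut-2-enoate F1. The natural tartrate gives the (S) epoxy alcohol, as it does for other 2-substituted allyl alcohols. Acylation with isobutyryl chloride 10 and pyridine at 0 °C comes back to the route at 13; the descriptor changes from S to R only because the CIP ranking of the two CH2O arms swaps on acylation.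

Step 3 is the second risk. SeO2 oxidations of alpha-methylstyrene-type alkenes give moderate yields and some over-oxidation to the enal. The fallback replaces selenium oxidation and acylation by allylic halogenation and carboxylate displacement. It sets out from 7: N-bromosuccinimide 2 in CHCl3 at reflux gives 2-(3-bromoprop-1-en-2-yl)-4-methoxy-5-methylphenyl (E)-2-methylbut-2-enoate F2. SN2 displacement with isobutyric acid and K2CO3 in DMF at 20 °C comes back to the route at 11, so 9 and step 4 are bypassed.

Step 2 is the third risk. The electron-rich ortho-bromophenoxide couples slowly, and the o-isopropenylphenol 6 can dimerise or be acylated incompletely in the wet mixture. The fallback replaces cross-coupling by carbonyl olefination and never frees 6. It sets out from phenol 1, so step 1 is not needed: ortho-acetylation with acetic acid in BF3·OEt2 at 90 °C (Friedel–Crafts/Fries type, same site selectivity as the bromination) gives 1-(2-hydroxy-5-methoxy-4-methylphenyl)ethan-1-one F3. Tigloyl chloride 5 with Et3N and DMAP in CH2Cl2 gives 2-acetyl-4-methoxy-5-methylphenyl (E)-2-methylbut-2-enoate F4. Ketone-selective methylenation with Zn/CH2Br2/TiCl4 in THF–CH2Cl2 (Takai–Lombardo) converts the acetyl group into the isopropenyl group and comes back to the route at 7.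

**Further compounds**
F1 | step 5 | 2-[(2S)-2-(hydroxymethyl)oxiran-2-yl]-4-methoxy-5-methylphenyl (E)-2-methylbut-2-enoate | C/C=C(\C)C(=O)Oc1cc(C)c(OC)cc1[C@]1(CO)CO1
F2 | step 3 | 2-(3-bromoprop-1-en-2-yl)-4-methoxy-5-methylphenyl (E)-2-methylbut-2-enoate | C/C=C(\C)C(=O)Oc1cc(C)c(OC)cc1C(=C)CBr
F3 | step 2 | 1-(2-hydroxy-5-methoxy-4-methylphenyl)ethan-1-one | CC(=O)c1cc(OC)c(C)cc1O
F4 | step 2 | 2-acetyl-4-methoxy-5-methylphenyl (E)-2-methylbut-2-enoate | C/C=C(\C)C(=O)Oc1cc(C)c(OC)cc1C(C)=O
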